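At 2.0 h, the end of the feed, the whole charge of J has gone in, so the final [X] is the charge less what stands unconverted. Reckon towards that end by rates.

the same everywhere: G 14 mM (held)
- oak: J 0.20 M (fed, over 2.0 h); Z 42 µM; run made earlier
- teal: J 0.20 M (fed, over 2.0 h); Z 28 µM; time 2.0 h
- ochre: J 0.40 M (fed, over 2.0 h); Z 28 µM; time 2.0 h
- amber: J 0.80 M (fed, over 2.0 h); Z 28 µM; time 2.0 h

- oak (time / min: X / %, J / %): 1.33: 0.8, 0.3; 4.00: 3.1, 0; 6.00: 4.4, 0.4; 10.0: 7.9, 0.8; 15.0: 11.7, 0; 20.0: 15.9, 0.6; 25.0: 20.6, 0.4

(scatter of a reading: 0.3 percentage points)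

- the numbers in the tables scatter with a standard deviation of 0.3 percentage points
- at the start none of G is in solution
- "hardly changes" means that all values lie within two and a half points (for a concentration: within two and a half percent of the largest)
- percentages count the whole charge, also what has not yet gone in
- no earlier run changes the charge of Z; that part of a forecast is a guess

* [X] at the end for teal, ochre, amber, in this order
* how the row runs (hardly changes / rises, then falls / falls all the way / rises all the way / falls, then rises)

Let cA be the charge of J, tf the feeding time and cC the charge of Z, and compute n = cA/(tf·cC), the J fed per second per Z.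

oak: n = 0.661 s⁻¹
teal: n = 0.992 s⁻¹
ochre: n = 1.98 s⁻¹
amber: n = 3.97 s⁻¹

Use this n, the demanded turnover that the feed asks of each Z, as the yardstick. Oak's X reads 20.6% of the charge at 25.0 min, an average of 0.654 s⁻¹ per Z, so oak's conversion kept pace with its feed, with J read at 0.8% or less. Treat J in oak as pseudo-steady: X forms at the feed rate.

Teal asks 1.50 times oak's n, ochre 3.00 times and amber 6.01 times. Oak's reading shows no ceiling c on turnover. Where n exceeds such a ceiling, X rises at c, the unconverted J accumulates, and

[X] at the end = c·cC·tf

My own reckoning puts [X] near the charge wherever n stays below c, and looks first for a shortfall in amber, whose n is the largest of the three asked.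

The forecast gives 0.197 M, 0.39 M and 0.76 M, says the row rises all the way, and warns that “oak only sets a lower bound on capacity”.

Teal gives 0.199 M, ochre 0.396 M and amber 0.469 M, so the row rises all the way, with J in amber at 41.4% of the charge at the end.

    E → Z + X (k = 35.0 s⁻¹)
    G ⇌ L, rate k2*(csat - [L]) (kL = 0.00490 s⁻¹)
    J + Z ⇌ Q (K = 87.0 L mol⁻¹, k = 2100 L mol⁻¹ s⁻¹)
    L + Q ⇌ E (K = 130 L mol⁻¹, k = 75000 L mol⁻¹ s⁻¹)

Hold n against the entry of G into solution, taken per Z at [L] = 0: that is 2.45 s⁻¹. Ochre's 1.98 s⁻¹ lies below it, and amber's 3.97 s⁻¹ lies above it. Amber delivered 2.33 s⁻¹ on average over the run, and its [L] of 6.08 × 10⁻⁴ M at the end makes the entry per Z 2.34 s⁻¹.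

All runs stem from a simulated flask from invented constants; scatter was added.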